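The cyclohexane carbons are numbered C1 (carbinol), C2 (CH bearing the chain), C3 (CMe2) to C6; C1' is the first chain carbon. Everything rests on the C2–C1' bond, the most hindered bond of the target, wedged between the fully substituted C1 and C3. A temporary C6 carbonyl turns C2 into the β-carbon of an achiral enone: copper-catalysed asymmetric conjugate addition of the complete C16 chain, as a homoallylic Grignard reagent, forges this bond, sets C2 and leaves a regiodefined C6–C1 enolate, stored as its silyl enol ether, through which the C1 oxygen later enters trans to the chain. The precursor pair is 2,4,4-trimethylcyclohex-2-enone and a farnesol-derived bromide; the carbonyl is excised afterwards.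

Key step: step 6

Remark: (2E,6E)-farnesol and 2,4,4-trimethylcyclohex-2-en-1-one are taken as purchasable; the sense of induction of the NHC ligand on this enone is to be assigned on a trial run and the enantiomer that gives (3S)-11 is used; "Rc" below stands for the (3E,7E,11E)-13-[(tert-butyldimethylsilyl)oxy]-3,7,11-trimethyltrideca-3,7,11-trien-1-yl group.

Step 1
Reactants: 1 (2E,6E)-farnesol
Product: 2 tert-butyl(dimethyl){[(2E,6E)-3,7,11-trimethyldodeca-2,6,10-trien-1-yl]oxy}silane (farnesyl TBS ether)
Conditions: TBSCl, imidazole, DMF, 0 °C to rt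
Reagents that add atoms: tert-butyldimethylsilyl chloride, CC(C)(C)[Si](C)(C)Cl
Why: Standard silyl ether protection of the primary allylic alcohol removes the only acidic proton so that the chain can later be carried as a Grignard reagent; no stereocenter is formed.

Step 2
Reactants: 2 farnesyl TBS ether
Product: 3 (2E,6E,10E)-12-[(tert-butyldimethylsilyl)oxy]-2,6,10-trimethyldodeca-2,6,10-trien-1-ol
Conditions: SeO2 (cat.), salicylic acid (cat.), t-BuOOH, CH2Cl2, 0 °C to rt, stopped at partial conversion with recycling of 2
Reagents that add atoms: selenium dioxide (catalytic oxygen carrier), O=[Se]=O; tert-butyl hydroperoxide, CC(C)(C)OO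
Why: Riley allylic oxidation (ene reaction of SeO2, then [2,3]-sigmatropic shift) should attack the terminal, most electron-rich trisubstituted alkene and oxidise its E-methyl group with retention of the E geometry, the 2,3-alkene being deactivated by the allylic oxygen; any enal 4 from over-oxidation is carried into step 3.

Step 3
Reactants: 3 terminal allylic alcohol
Product: 4 (2E,6E,10E)-12-[(tert-butyldimethylsilyl)oxy]-2,6,10-trimethyldodeca-2,6,10-trienal
Conditions: MnO2, CH2Cl2, rt
Reagents that add atoms: none
Why: MnO2 oxidation is selective for allylic alcohols and should give the conjugated E-enal without touching the silyl ether or the alkene geometry.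

Step 4
Reactants: 4 enal
Product: 5 tert-butyl(dimethyl){[(2E,6E,10E)-3,7,11-trimethyltrideca-2,6,10,12-tetraen-1-yl]oxy}silane (terminal 1,3-diene)
Conditions: Ph3PCH3Br, t-BuOK, THF, 0 °C to rt
Reagents that add atoms: methyltriphenylphosphonium bromide, C[P+](c1ccccc1)(c1ccccc1)c1ccccc1.[Br-]
Why: Wittig methylenation of the unhindered enal with the non-stabilised ylide installs the terminal vinyl group, and the existing E-alkenes are not affected.

Step 5
Reactants: 5 terminal 1,3-diene
Product: 7 tert-butyl{[(2E,6E,10E)-13-bromo-3,7,11-trimethyltrideca-2,6,10-trien-1-yl]oxy}dimethylsilane (homoallylic bromide), via alkylzirconocene chloride 6 (not isolated)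
Conditions: Cp2Zr(H)Cl, THF, rt; then NBS, 0 °C
Reagents that add atoms: N-bromosuccinimide, O=C1CCC(=O)N1Br
Why: Hydrozirconation adds Zr–H in a 1,2 sense across the monosubstituted vinyl terminus of the diene, the only alkene reactive towards Cp2Zr(H)Cl, placing zirconium on the terminal carbon, and NBS should cleave the C–Zr bond of 6 to the primary bromide faster than it reacts with the trisubstituted alkenes.

Step 6
Reactants: 7 homoallylic bromide; 8 2,4,4-trimethylcyclohex-2-en-1-one
Product: 11 trimethyl{[(3S)-2,4,4-trimethyl-3-Rc-cyclohex-1-en-1-yl]oxy}silane (TMS enol ether), via Grignard reagent 9 (not isolated), via bromomagnesium enolate 10 (not isolated)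
Conditions: Mg, Et2O, rt; then Cu(OTf)2 (cat.), 1-mesityl-3-(1-hydroxy-4-methylpentan-2-yl)-4,5-dihydroimidazolium hexafluorophosphate (single enantiomer, cat.), Et2O, −30 °C, slow addition of 8; then TMSCl, Et3N, DMPU, −30 °C to rt
Reagents that add atoms: chlorotrimethylsilane, C[Si](C)(C)Cl
Why: Magnesium inserts into the primary C–Br bond of 7 to give Grignard reagent 9, which reduces the divalent copper salt to monovalent copper and deprotonates the ligand; the resulting chiral alkoxy-NHC alkylcopper species π-complexes enone 8, adds oxidatively at C3 (trivalent copper intermediate) and reductively eliminates to form the C3–CH2 bond and enolate 10, which TMSCl captures on oxygen as 11. The closest known reaction type is the copper/NHC-catalysed asymmetric conjugate addition of Grignard reagents to α-methyl cyclic enones with trapping of the magnesium enolate, here burdened additionally by the gem-dimethyl group at C4. No ring is closed. The one new stereocenter (C3 of the ring, C2 of the target) is set by the chiral ligand, which differentiates the enantiotopic faces of the flat enone. The step needs 1,4- over 1,2-addition at a β-carbon next to a quaternary carbon: the β-carbon carries only hydrogen, the carbonyl is shielded by the α-methyl group, NHC–copper catalysts of this kind are reactive enough to build quaternary centers, and slow addition of 8 at low temperature should keep uncatalysed attack down. Because the enolate is silylated and never protonated, its position (towards the methyl-bearing carbon) is preserved for step 7, and the Grignard reagent is used cold so that reversible cyclopropylcarbinyl rearrangement cannot scramble the neighbouring E-alkene.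

Step 7
Reactants: 11 TMS enol ether
Product: 13 (2R,3S)-2-hydroxy-2,4,4-trimethyl-3-Rc-cyclohexan-1-one, via potassium enolate 12 (not isolated)
Conditions: t-BuOK, THF, −40 °C; then trans-2-(phenylsulfonyl)-3-phenyloxaziridine, −78 °C; aq. NH4Cl at −78 °C
Reagents that add atoms: 2-(phenylsulfonyl)-3-phenyloxaziridine, O=S(=O)(N1OC1c1ccccc1)c1ccccc1
Why: tert-Butoxide cleaves the O–Si bond to the regiodefined tetrasubstituted potassium enolate 12, and Davis oxidation (enolate hydroxylation by the N-sulfonyloxaziridine, which does not epoxidise isolated alkenes) should deliver oxygen to C2 on the face opposite the neighbouring C3 side chain, setting the tertiary alcohol trans to the chain (2R).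

Step 8
Reactants: 13 α-hydroxy ketone
Product: 14 N'-[(1E,2R,3S)-2-hydroxy-2,4,4-trimethyl-3-Rc-cyclohexylidene]-4-methylbenzenesulfonohydrazide (tosylhydrazone)
Conditions: TsNHNH2, EtOH, 50 °C
Reagents that add atoms: p-toluenesulfonohydrazide, Cc1ccc(cc1)S(=O)(=O)NN
Why: Hydrazone condensation at a ketone hindered on one side only should proceed under neutral conditions that the tertiary alcohol and the silyl ether tolerate; the C=N geometry (E expected) is of no consequence.

Step 9
Reactants: 14 tosylhydrazone
Product: 16 (1S,2S)-1,3,3-trimethyl-2-Rc-cyclohexan-1-ol (TBS ether of the target), via N-alkyl tosylhydrazide 15 (not isolated)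
Conditions: catecholborane (excess), CHCl3, 0 °C to rt; then NaOAc·3H2O, reflux
Reagents that add atoms: none
Why: Catecholborane reduction of the tosylhydrazone (a neutral Wolff–Kishner-type deoxygenation) adds hydride to C=N to give hydrazide 15 as its boron derivative, acetate then triggers loss of p-toluenesulfinate and the diazene extrudes N2, turning C=O into CH2 without base, so that neither stereocenter, the alkenes nor the silyl ether should be touched.

Step 10
Reactants: 16 TBS ether of the target
Product: 17 preluffariellolide A, (2E,6E,10E)-13-[(1S,2S)-2-hydroxy-2,6,6-trimethylcyclohexyl]-3,7,11-trimethyltrideca-2,6,10-trien-1-ol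
Conditions: TBAF, THF, 0 °C to rt
Reagents that add atoms: none
Why: Fluoride-mediated desilylation liberates the primary allylic alcohol; the tertiary alcohol and both stereocenters are inert.

Compound list
1 | (2E,6E)-farnesol | C/C(=C\CO)CC/C=C(\C)CCC=C(C)C | starting material
2 | farnesyl TBS ether | C/C(=C\CO[Si](C)(C)C(C)(C)C)CC/C=C(\C)CCC=C(C)C | intermediate
3 | (2E,6E,10E)-12-[(tert-butyldimethylsilyl)oxy]-2,6,10-trimethyldodeca-2,6,10-trien-1-ol | C/C(=C\CO[Si](C)(C)C(C)(C)C)CC/C=C(\C)CC/C=C(\C)CO | intermediate
4 | (2E,6E,10E)-12-[(tert-butyldimethylsilyl)oxy]-2,6,10-trimethyldodeca-2,6,10-trienal | C/C(=C\CO[Si](C)(C)C(C)(C)C)CC/C=C(\C)CC/C=C(\C)C=O | intermediate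
5 | tert-butyl(dimethyl){[(2E,6E,10E)-3,7,11-trimethyltrideca-2,6,10,12-tetraen-1-yl]oxy}silane | C/C(=C\CO[Si](C)(C)C(C)(C)C)CC/C=C(\C)CC/C=C(\C)C=C | intermediate
6 | chlorobis(cyclopentadienyl)(Rc)zirconium, alkylzirconocene chloride (cyclopentadienyl rings drawn σ-bonded) | C/C(=C\CO[Si](C)(C)C(C)(C)C)CC/C=C(\C)CC/C=C(\C)CC[Zr](Cl)(C1C=CC=C1)C1C=CC=C1 | intermediate
7 | tert-butyl{[(2E,6E,10E)-13-bromo-3,7,11-trimethyltrideca-2,6,10-trien-1-yl]oxy}dimethylsilane | C/C(=C\CO[Si](C)(C)C(C)(C)C)CC/C=C(\C)CC/C=C(\C)CCBr | intermediate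
8 | 2,4,4-trimethylcyclohex-2-en-1-one | CC1=CC(C)(C)CCC1=O | starting material
9 | Rc-magnesium bromide (homoallylic Grignard reagent) | C/C(=C\CO[Si](C)(C)C(C)(C)C)CC/C=C(\C)CC/C=C(\C)CC[Mg]Br | intermediate
10 | bromomagnesium (3S)-2,4,4-trimethyl-3-Rc-cyclohex-1-en-1-olate | C/C(=C\CO[Si](C)(C)C(C)(C)C)CC/C=C(\C)CC/C=C(\C)CC[C@H]1C(C)(C)CCC(O[Mg]Br)=C1C | intermediate
11 | trimethyl{[(3S)-2,4,4-trimethyl-3-Rc-cyclohex-1-en-1-yl]oxy}silane | C/C(=C\CO[Si](C)(C)C(C)(C)C)CC/C=C(\C)CC/C=C(\C)CC[C@H]1C(C)(C)CCC(O[Si](C)(C)C)=C1C | intermediate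
12 | potassium (3S)-2,4,4-trimethyl-3-Rc-cyclohex-1-en-1-olate | C/C(=C\CO[Si](C)(C)C(C)(C)C)CC/C=C(\C)CC/C=C(\C)CC[C@H]1C(C)(C)CCC([O-])=C1C.[K+] | intermediate
13 | (2R,3S)-2-hydroxy-2,4,4-trimethyl-3-Rc-cyclohexan-1-one | C/C(=C\CO[Si](C)(C)C(C)(C)C)CC/C=C(\C)CC/C=C(\C)CC[C@H]1C(C)(C)CCC(=O)[C@]1(C)O | intermediate
14 | N'-[(1E,2R,3S)-2-hydroxy-2,4,4-trimethyl-3-Rc-cyclohexylidene]-4-methylbenzenesulfonohydrazide | C/C(=C\CO[Si](C)(C)C(C)(C)C)CC/C=C(\C)CC/C=C(\C)CC[C@H]1C(C)(C)CC/C(=N\NS(=O)(=O)c2ccc(C)cc2)[C@]1(C)O | intermediate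
15 | N'-[(2R,3S)-2-hydroxy-2,4,4-trimethyl-3-Rc-cyclohexyl]-4-methylbenzenesulfonohydrazide (both C1 epimers, boron-bound in the flask) | C/C(=C\CO[Si](C)(C)C(C)(C)C)CC/C=C(\C)CC/C=C(\C)CC[C@H]1C(C)(C)CCC(NNS(=O)(=O)c2ccc(C)cc2)[C@]1(C)O | intermediate
16 | (1S,2S)-1,3,3-trimethyl-2-Rc-cyclohexan-1-ol | C/C(=C\CO[Si](C)(C)C(C)(C)C)CC/C=C(\C)CC/C=C(\C)CC[C@H]1C(C)(C)CCC[C@]1(C)O | intermediate
17 | preluffariellolide A | C/C(=C\CO)CC/C=C(\C)CC/C=C(\C)CC[C@H]1C(C)(C)CCC[C@]1(C)O | target

Total step count: 10
Longest linear sequence: 10 steps (1 to 17; enone 8 is purchased and enters in step 6)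

Steps most likely to fail

1. Step 6. Conjugate addition at a β-carbon flanked by the quaternary C4 and the α-methyl group may be slow, so that direct 1,2-addition of the Grignard reagent or poor facial discrimination takes over. The fallback sets out from diene 5 and enone 8 and returns at 11. Alkylzirconocene chloride 6 is generated from 5 as in the first half of step 5 (Cp2Zr(H)Cl, CH2Cl2, rt). Without halogenation it is added to 8 with CuCl/AgNTf2 (monovalent copper), a BINOL-derived phosphoramidite ligand and TMSCl in Et2O at rt. The soft alkylzirconocene should not add 1,2. The chlorozirconocene enolate F1 formed by conjugate addition is silylated in the flask (TMSCl, Et3N) to give 11.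

2. Step 9. Hydride transfer to the hindered C=N bond may be sluggish, or the neighbouring hydroxyl may be lost by elimination at the diazene stage. The fallback sets out from 13 and returns at 16. NaBH4 (MeOH, 0 °C) should reduce the ketone to the (1R,2R,3S)-diol F2; axial hydride delivery is expected, and the epimer would serve equally. Phenyl chlorothionoformate, pyridine and DMAP (CH2Cl2, 0 °C) acylate only the secondary hydroxyl to give the O-phenyl thionocarbonate F3. Barton–McCombie deoxygenation (Bu3SnH, AIBN, toluene, 90 °C) then gives 16.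

3. Step 7. Proton transfer between enolate and product, capture of the enolate by the sulfonimine by-product, or eroded facial selectivity at the hindered tetrasubstituted enolate may lower the return. The fallback sets out from 11 and returns at 13 by a Rubottom oxidation under neutral conditions. Dimethyldioxirane (1 equiv, acetone/CH2Cl2, −78 °C) should epoxidise the far more electron-rich enol ether alkene from the face opposite the chain to the silyloxy epoxide F4. On warming, F4 opens with 1,4-silyl shift to the α-silyloxy ketone F5. K2CO3 in MeOH at 0 °C then frees the tertiary alcohol to give 13.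

Further compounds
F1 | step 6 | chlorobis(cyclopentadienyl)zirconium (3S)-2,4,4-trimethyl-3-Rc-cyclohex-1-en-1-olate | C/C(=C\CO[Si](C)(C)C(C)(C)C)CC/C=C(\C)CC/C=C(\C)CC[C@H]1C(C)(C)CCC(O[Zr](Cl)(C2C=CC=C2)C2C=CC=C2)=C1C
F2 | step 9 | (1R,2R,3S)-2,4,4-trimethyl-3-Rc-cyclohexane-1,2-diol | C/C(=C\CO[Si](C)(C)C(C)(C)C)CC/C=C(\C)CC/C=C(\C)CC[C@H]1C(C)(C)CC[C@@H](O)[C@]1(C)O
F3 | step 9 | O-[(1R,2R,3S)-2-hydroxy-2,4,4-trimethyl-3-Rc-cyclohexyl] O-phenyl carbonothioate | C/C(=C\CO[Si](C)(C)C(C)(C)C)CC/C=C(\C)CC/C=C(\C)CC[C@H]1C(C)(C)CC[C@@H](OC(=S)Oc2ccccc2)[C@]1(C)O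
F4 | step 7 | trimethyl{[(1R,2S,6R)-1,3,3-trimethyl-2-Rc-7-oxabicyclo[4.1.0]heptan-6-yl]oxy}silane (silyloxy epoxide, oxygen trans to the chain) | C/C(=C\CO[Si](C)(C)C(C)(C)C)CC/C=C(\C)CC/C=C(\C)CC[C@H]1C(C)(C)CC[C@]2(O[Si](C)(C)C)O[C@]12C
F5 | step 7 | (2R,3S)-2,4,4-trimethyl-3-Rc-2-[(trimethylsilyl)oxy]cyclohexan-1-one | C/C(=C\CO[Si](C)(C)C(C)(C)C)CC/C=C(\C)CC/C=C(\C)CC[C@H]1C(C)(C)CCC(=O)[C@]1(C)O[Si](C)(C)C
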